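| setting | epsilon | beta | theta | zeta | eta |
|---|---|---|---|---|---|
| substrate | 120 mM | 72.0 mM | 120 mM | 120 mM | 60.0 mM |
| catalyst | 6.00 mM | 6.00 mM | 12.0 mM | 6.00 mM | 3.00 mM |
| target |  |  |  | 36.0 mM |  |
| time |  |  |  |  | 160 s |

| epsilon run: time / s | epsilon run: [target] / mM | beta run: time / s | beta run: [target] / mM | theta run: time / s | theta run: [target] / mM | zeta run: time / s | zeta run: [target] / mM |
|---|---|---|---|---|---|---|---|
| 7.1 | 2.9 | 7.1 | 1.9 | 7.1 | 6.0 | 7.1 | 39.9 |
| 22 | 7.5 | 22 | 6.2 | 22 | 16.9 | 22 | 44.4 |
| 41 | 15.8 | 41 | 10.5 | 41 | 28.9 | 41 | 52.5 |
| 65 | 23.0 | 65 | 16.1 | 65 | 43.7 | 65 | 59.2 |
| 93 | 32.6 | 93 | 21.7 | 93 | 58.5 | 93 | 68.7 |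
| 130 | 45.4 | 130 | 28.0 | 130 | 72.5 | 130 | 80.6 |
| 160 | 52.1 | 160 | 33.0 | 160 | 82.7 | 160 | 87.9 |

(each reading ± 0.6 mM)

* the exponent of [substrate] in the starting rate at the charge of the epsilon run (at the point where two percent of the substrate have become target) (one fixed amount of target, the same in the runs compared)
* the exponent of [catalyst] in the starting rate at the charge of the epsilon run (at the point where two percent of the substrate have become target)
* the beta run starts with 48.0 mM less of substrate than the epsilon run, and with no target. Compared where both hold the same amount of substrate, once fifteen percent of what the beta run was charged with has turned into target, is the beta run faster, slower or alike (within a tenth)?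
* target in the eta run at 160 s, as a share of the substrate charged

- Overall: substrate -> target, with catalyst as catalyst.
- Constant volume, constant temperature.
- Bound and free are read together.
- An order is taken over about fifteen percent of the charge, up and down.

- Start from a one-step world, where catalyst and substrate meet and give target at a rate proportional to both. The share of the charge turned then depends on time and catalyst charge through their product, and the size of the substrate charge drops out of a first-order flask.
- Use that as a bench rule. Read every flask on the catalyst clock, which for the eta run stands at 80.0 s, being the time multiplied by the catalyst charge over that of the epsilon run.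
- Test the catalyst side. Interpolating the readings, the theta run reaches a quarter of its charge at 42.8 s, which is 85.6 s on the clock, and the epsilon run needs 85.4 s. The clock holds between these two runs.
- Test the substrate side, where the rule stops. Interpolated the same way, the beta run reaches a quarter at 74.5 s, so the epsilon run over the beta run gives a ratio of 1.15, not one. The gap of 10.9 s stands above the 1.75 s that one reading's scatter is worth in time in the epsilon run.
- Turn that ratio into an order. With catalyst held and a rate that is a power of substrate, the time to a fixed share goes as the charge to the power of one minus the order, which gives a reading of 0.732 as an average between these two charges.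
- Reckon the eta run on the clock. At that clock reading, interpolation gives a share of 26.5% in the beta run and 23.5% in the epsilon run. Carry that trend on to the eta charge and commit to 27.3%.
- Set the forecast beside this. It gives 0.42 for substrate, 1.05 for catalyst, alike for the comparison and 25.7% for the eta run, a share lower than this reckoning. It reads “no clear catalyst decay” from the runs.
- Read the flask. The simulation gives 0.75 for substrate, 0.99 for catalyst, alike for the comparison and 27.2% for the eta run.

    catalyst + substrate → target + catalyst (0.7720 M⁻¹ s⁻¹)
    catalyst + substrate ⇌ idle catalyst-substrate complex, settled at all times (3.100 M⁻¹)

- Substrate parks catalyst in the idle catalyst-substrate complex (substrate inhibition): take that pairing away and the order in substrate at the epsilon charge goes from 0.75 to 1.0. With the pairing taken away, the eta run at 80.0 s on the clock gives 31.0%, against 27.2% as it stands. On the same clock the one-step reaction, with the pairing taken away, reaches a quarter at 62.1 s, the theta run as it stands later at 83.9 s, and at the start of the theta run about 72.9% of its catalyst is free.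

(The numbers in the tables are calculated with constants of no real substance; scatter was added.)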